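At the meeting, the beta run was taken up first: it closed with G at 36.8 % of the X charged and X at 0.7 %. The theta run, charged with more X, closed with G at 68.7 %, a higher share. The flasks, readings and questions before the meeting were these.

all flasks: J 5 mol%

| flask | X | remark | time |
|---|---|---|---|
| beta | 0.013 M | run made earlier |  |
| theta | 0.039 M | run made earlier |  |
| Monday's | 0.022 M |  | 30 min |
| Wednesday's | 0.060 M |  | 30 min |

| run | time / min | G / % | X / % |
|---|---|---|---|
| beta | 8.00 | 21.6 | 35.3 |
| beta | 15.0 | 32.1 | 12.4 |
| beta | 25.0 | 36.7 | 2.7 |
| beta | 30.0 | 36.8 | 0.7 |
| theta | 2.50 | 27.1 | 57.0 |
| theta | 6.00 | 54.6 | 18.3 |
| theta | 12.0 | 67.2 | 2.1 |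
| theta | 30.0 | 68.7 | 0 |

(readings scatter by 0.3 percentage points)

- the average divides the monomer in chains by the number of chains begun, living and dead together
- the earlier runs do not show the number of chains; that part of a forecast is a guess

1. which of the two ends with the longer chains by the average number of monomer units in a chain (chains begun, living or dead) ("neither" if they lie within 10 %) (Monday's / Wednesday's / neither)
2. average number of monomer units in a chain (chains begun, living or dead) at the end, Monday's
3. average number of monomer units in a chain (chains begun, living or dead) at the end, Wednesday's

The first speaker proposed to carry one quantity through the discussion, the ration 20.0, meaning the X charged per J charged. She argued that the length asked for is the G share times the ration, divided by the share of J that began a chain, the initiation efficiency. The loading is the same in the four flasks, so the ration is too.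

The second speaker replied that the earlier runs do not show the chains, so that efficiency is unknown. The first speaker therefore proposed a reckoning of her own: if each J charged begins one chain, the beta run stands at 7.36 and the theta run at 13.7. Monday's charge lies between those two and Wednesday's lies above theta's. If the G share goes on rising with the charge, Wednesday's figure is the higher, and she committed to Wednesday's.

The forecast also named Wednesday's, with 11.5 for Monday's and 16.5 for Wednesday's, and cautioned: “The chain count is a guess, and incomplete initiation would raise both.”

The flasks gave Wednesday's, at 17.5 against 13.1 for Monday's.

    X + L → G + L, rate k1*[L]*[X] (k = 2.60 L mol⁻¹ s⁻¹)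
    X → D (k = 0.00140 s⁻¹)
    X + J → L + G (k = 0.230 L mol⁻¹ s⁻¹)

Monday's ended with X at 0.17 % of the X charged but J at 19 % of its own charge, and G stood at 53.2 % of the X charged. The ration turns those figures into 13.1 units per chain. Wednesday's ended with G at 77.8 % of the X charged and J at 11 % of its own charge, and the same ration gives 17.5 units per chain.

The earlier runs and the new flask stem from a simulated flask for an exercise, and the scatter is random.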